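**Retrosynthetic overview**
1. Cut both prenyl groups at the quaternary carbon C8. The last one goes on by alkylative dearomatisation and the first by aromatic C-prenylation of 6-benzoyl-5,7-dihydroxy-2,2-dimethyl-2H-chromene, both using prenyl bromide.
2. The key bond is C4–C4a of the chromene. It comes from an intermolecular aldol-type condensation of a phenol (reacting as a phenolic enolate) with 3-methylbut-2-enal, followed by loss of water and oxa-6π closure. Both hydroxyls ortho to the benzoyl group are masked as MOM ethers, so only the para oxygen can close and only the 6-benzoyl isomer can form.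
3. The 4-hydroxy-2,6-bis(MOM) benzophenone comes from directed ortho-lithiation of a TIPS-blocked 3,5-bis(MOM) phenol and acylation with N-methoxy-N-methylbenzamide. The phenol comes from phloroglucinol.
4. Ring order: the carbocycle (ring A) is bought as phloroglucinol, the pyran (ring B) is closed in step 5, and ring A is dearomatised in the last step.

**Assumption:** the target has no stereocentre, because C8 carries two identical prenyl groups and the only ring alkene is necessarily cis. It is therefore achiral and needs no asymmetric step. The SMILES shows one tautomer of a rapidly equilibrating enolised β-triketone.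

**Step 1**
Reactants: 1 phloroglucinol (anhydrous benzene-1,3,5-triol)
Product: 2 3,5-bis(methoxymethoxy)phenol
Conditions: NaH (2.1 equiv), MOMCl (2.05 equiv), DMF, 0 °C to rt; chromatography
Reagents that add atoms: chloromethyl methyl ether (MOMCl), COCCl
Why: In this Williamson-type O-alkylation the hard electrophile reacts at phenoxide oxygen, two equivalents make the bis-ether the main component (about 40 %) of a statistical mixture that separates easily by polarity, and no stereocentre is formed.

**Step 2**
Reactants: 2 3,5-bis(methoxymethoxy)phenol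
Product: 3 [3,5-bis(methoxymethoxy)phenoxy]triisopropylsilane
Conditions: TIPSCl (1.2 equiv), imidazole (2 equiv), DMF, rt
Reagents that add atoms: triisopropylsilyl chloride (TIPSCl), CC(C)[Si](Cl)(C(C)C)C(C)C
Why: Standard silyl ether formation gives a bulky, non-coordinating TIPS group that removes the acidic proton and shields both positions next to it, which prepares the site-selective lithiation.

**Step 3**
Reactants: 3 [3,5-bis(methoxymethoxy)phenoxy]triisopropylsilane; 4 N-methoxy-N-methylbenzamide
Product: 7 {2,6-bis(methoxymethoxy)-4-[(triisopropylsilyl)oxy]phenyl}(phenyl)methanone, via aryllithium 5 (not isolated), via lithium hemiaminal adduct 6 (not isolated)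
Conditions: n-BuLi (1.15 equiv), THF, 0 °C, 1 h; then 4 (1.2 equiv), −78 °C to 0 °C; H2O quench
Reagents that add atoms: none
Why: In this directed ortho-metalation and Weinreb ketone synthesis the two MOM groups cooperatively steer n-BuLi to the carbon between them, and the chelated tetrahedral adduct 6 cannot accept a second aryllithium, so the ketone is released only on quenching.

**Step 4**
Reactants: 7 {2,6-bis(methoxymethoxy)-4-[(triisopropylsilyl)oxy]phenyl}(phenyl)methanone
Product: 8 [4-hydroxy-2,6-bis(methoxymethoxy)phenyl](phenyl)methanone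
Conditions: TBAF (1.1 equiv), AcOH (1.1 equiv), THF, 0 °C
Reagents that add atoms: none
Why: Fluoride-driven desilylation, buffered by AcOH, frees only the phenol para to the ketone and leaves the MOM acetals untouched.

**Step 5 (key step)**
Reactants: 8 [4-hydroxy-2,6-bis(methoxymethoxy)phenyl](phenyl)methanone; 9 3-methylbut-2-enal (prenal)
Product: 12 [5,7-bis(methoxymethoxy)-2,2-dimethyl-2H-chromen-6-yl](phenyl)methanone, via aldol adduct 10 (not isolated), via ortho-quinone methide 11 (not isolated)
Conditions: 9 (3 equiv, in portions), ethylenediammonium diacetate (20 mol %), 4 Å molecular sieves, toluene, 110 °C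
Reagents that add atoms: none
Why: In this aldol-type (Knoevenagel) condensation and oxa-6π electrocyclisation cascade the ortho carbon of 8 (activated by three oxygens, deactivated only inductively by the twisted meta benzoyl group) adds to the activated aldehyde carbon of 9, adduct 10 loses water to 11, and 11 closes on the only free oxygen; the two ortho carbons are equivalent, so one regioisomer results, and the carbinol stereocentre of racemic 10 vanishes on dehydration.

**Step 6**
Reactants: 12 [5,7-bis(methoxymethoxy)-2,2-dimethyl-2H-chromen-6-yl](phenyl)methanone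
Product: 13 (5,7-dihydroxy-2,2-dimethyl-2H-chromen-6-yl)(phenyl)methanone
Conditions: HCl (1.25 M in MeOH), 40 °C, 1–2 h
Reagents that add atoms: none
Why: Acid-catalysed acetal exchange (methanolysis) removes the aryl MOM ethers, helped by the neighbouring carbonyl, under conditions that 2,2-dimethylchromenes tolerate.

**Step 7**
Reactants: 13 (5,7-dihydroxy-2,2-dimethyl-2H-chromen-6-yl)(phenyl)methanone; 14 1-bromo-3-methylbut-2-ene (prenyl bromide)
Product: 15 [5,7-dihydroxy-2,2-dimethyl-8-(3-methylbut-2-en-1-yl)-2H-chromen-6-yl](phenyl)methanone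
Conditions: 14 (1.1 equiv), KOH (2 equiv), H2O–MeOH 4:1, 0 °C to rt; then 1 M HCl
Reagents that add atoms: none
Why: This is C-alkylation of an ambident acylphloroglucinol phenolate, in which the protic medium hydrogen-bonds the oxygens so the soft allylic bromide is attacked in SN2 fashion by C8, the only unsubstituted nucleophilic ring carbon, and the dienone re-aromatises.

**Step 8**
Reactants: 15 [5,7-dihydroxy-2,2-dimethyl-8-(3-methylbut-2-en-1-yl)-2H-chromen-6-yl](phenyl)methanone; 14 1-bromo-3-methylbut-2-ene (prenyl bromide)
Product: 16 6-benzoyl-7-hydroxy-2,2-dimethyl-8,8-bis(3-methylbut-2-en-1-yl)-2H-chromen-5(8H)-one (target)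
Conditions: NaOMe (2.2 equiv), 14 (1.5 equiv), MeOH, 0 °C to rt; cold 1 M HCl work-up, below 30 °C, light excluded
Reagents that add atoms: none
Why: In this lupulone-type alkylative dearomatisation the phenolate of 15 is alkylated again at C8, because attack there keeps the C3–C4 alkene conjugated and gives a strongly stabilised enolised β-triketone whose anion resists further alkylation, and the new quaternary carbon bears two identical prenyl groups, so it is not a stereocentre.

**Compound list**
1 | phloroglucinol | Oc1cc(O)cc(O)c1 | starting material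
2 | 3,5-bis(methoxymethoxy)phenol | COCOc1cc(O)cc(OCOC)c1 | intermediate
3 | [3,5-bis(methoxymethoxy)phenoxy]triisopropylsilane | COCOc1cc(OCOC)cc(O[Si](C(C)C)(C(C)C)C(C)C)c1 | intermediate
4 | N-methoxy-N-methylbenzamide | CON(C)C(=O)c1ccccc1 | starting material
5 | {2,6-bis(methoxymethoxy)-4-[(triisopropylsilyl)oxy]phenyl}lithium (formed in the flask) | [Li]c1c(OCOC)cc(O[Si](C(C)C)(C(C)C)C(C)C)cc1OCOC | intermediate
6 | lithium hemiaminal (tetrahedral) adduct of 5 and 4, racemic (formed in the flask) | [Li]OC(N(C)OC)(c1ccccc1)c1c(OCOC)cc(O[Si](C(C)C)(C(C)C)C(C)C)cc1OCOC | intermediate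
7 | {2,6-bis(methoxymethoxy)-4-[(triisopropylsilyl)oxy]phenyl}(phenyl)methanone | COCOc1cc(O[Si](C(C)C)(C(C)C)C(C)C)cc(OCOC)c1C(=O)c1ccccc1 | intermediate
8 | [4-hydroxy-2,6-bis(methoxymethoxy)phenyl](phenyl)methanone | COCOc1cc(O)cc(OCOC)c1C(=O)c1ccccc1 | intermediate
9 | 3-methylbut-2-enal | CC(C)=CC=O | starting material
10 | [4-hydroxy-3-(1-hydroxy-3-methylbut-2-en-1-yl)-2,6-bis(methoxymethoxy)phenyl](phenyl)methanone, racemic (formed in the flask) | COCOc1cc(O)c(C(O)C=C(C)C)c(OCOC)c1C(=O)c1ccccc1 | intermediate
11 | (6Z)-4-benzoyl-3,5-bis(methoxymethoxy)-6-(3-methylbut-2-en-1-ylidene)cyclohexa-2,4-dien-1-one (formed in the flask) | CC(C)=C/C=C1\C(=O)C=C(OCOC)C(C(=O)c2ccccc2)=C1OCOC | intermediate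
12 | [5,7-bis(methoxymethoxy)-2,2-dimethyl-2H-chromen-6-yl](phenyl)methanone | COCOc1cc2OC(C)(C)C=Cc2c(OCOC)c1C(=O)c1ccccc1 | intermediate
13 | (5,7-dihydroxy-2,2-dimethyl-2H-chromen-6-yl)(phenyl)methanone | Oc1cc2OC(C)(C)C=Cc2c(O)c1C(=O)c1ccccc1 | intermediate
14 | 1-bromo-3-methylbut-2-ene | CC(C)=CCBr | starting material
15 | [5,7-dihydroxy-2,2-dimethyl-8-(3-methylbut-2-en-1-yl)-2H-chromen-6-yl](phenyl)methanone | CC(C)=CCc1c(O)c(C(=O)c2ccccc2)c(O)c2C=CC(C)(C)Oc12 | intermediate
16 | 6-benzoyl-7-hydroxy-2,2-dimethyl-8,8-bis(3-methylbut-2-en-1-yl)-2H-chromen-5(8H)-one (achiral) | CC(C)=CCC1(CC=C(C)C)C(O)=C(C(=O)c2ccccc2)C(=O)C2=C1OC(C)(C)C=C2 | target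

**Total step count:** 8. **Longest linear sequence:** 8 steps (1 to 16).

**Three steps most likely to fail**

**Step 5.** Phenol 8 has a single free hydroxyl and carries an aroyl group, so the aldol-type addition may be slow and prenal may self-condense first.
- The fallback sets out from 8 and comes back at 12.
- Phenol 8 is O-alkylated with 3-chloro-3-methylbut-1-yne (CuCl2·2H2O 1 mol %, DBU, MeCN, 0 °C). This gives the aryl 1,1-dimethylpropargyl ether F1.
- Heating F1 in o-xylene at 140 °C triggers an aromatic propargyl Claisen rearrangement, a 1,5-hydrogen shift and oxa-6π closure.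
- The result is the same single chromene 12, because both ortho positions are equivalent.

**Step 7.** O-prenylation, hydrolysis of the bromide and partial double alkylation can erode the yield of 15. Any doubly alkylated material is already 16 and is kept.
- The fallback sets out from 8 and comes back at 15. It installs the first prenyl group by a sigmatropic shift before ring B is made.
- 2-Methylbut-3-en-2-ol is treated with n-BuLi and then Boc2O in THF. This gives tert-butyl 2-methylbut-3-en-2-yl carbonate F2.
- Pd(PPh3)4 (5 mol %, zerovalent palladium) in THF at 0 °C couples this carbonate with 8. The product is the aryl 1,1-dimethylallyl ether F3.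
- Heating in toluene at 110 °C brings about the aromatic Claisen rearrangement to the ortho-prenyl phenol F4.
- Condensation with 9 under the conditions of step 5 can then occur only at the one remaining ortho carbon. It gives the 8-prenyl chromene bis-MOM ether F5.
- Methanolysis as in step 6, at rt to avoid chroman formation, delivers 15.

**Step 8.** Alkylation could compete at oxygen or at the ring-fusion carbon C4a. The 2H-pyran of the product can also open thermally or photochemically and re-close on the other carbonyl oxygen.
- The fallback sets out from 1 (with 14) and comes back at 16. It dearomatises before ring B exists.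
- Friedel–Crafts benzoylation of 1 (PhCOCl, AlCl3, nitrobenzene, 65 °C) gives 2,4,6-trihydroxybenzophenone F6.
- Exhaustive C-prenylation with 14 (3.3 equiv, aqueous KOH, 0 °C) stops at the lupulone-type triprenyl dienone F7.
- Dehydrogenation of its lone ring-bound prenyl group with (diacetoxyiodo)benzene and TEMPO in THF (−78 °C to rt) gives the alkylidene trione F8.
- This trione closes by oxa-6π electrocyclisation on the oxygen next to the quaternary carbon, which preserves the chelated β-triketone and gives 16.

**Further compounds**
F1 | step 5 | [2,6-bis(methoxymethoxy)-4-(2-methylbut-3-yn-2-yloxy)phenyl](phenyl)methanone | C#CC(C)(C)Oc1cc(OCOC)c(C(=O)c2ccccc2)c(OCOC)c1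
F2 | step 7 | tert-butyl 2-methylbut-3-en-2-yl carbonate | C=CC(C)(C)OC(=O)OC(C)(C)C
F3 | step 7 | [2,6-bis(methoxymethoxy)-4-(2-methylbut-3-en-2-yloxy)phenyl](phenyl)methanone | C=CC(C)(C)Oc1cc(OCOC)c(C(=O)c2ccccc2)c(OCOC)c1
F4 | step 7 | [4-hydroxy-2,6-bis(methoxymethoxy)-3-(3-methylbut-2-en-1-yl)phenyl](phenyl)methanone | CC(C)=CCc1c(O)cc(OCOC)c(C(=O)c2ccccc2)c1OCOC
F5 | step 7 | [5,7-bis(methoxymethoxy)-2,2-dimethyl-8-(3-methylbut-2-en-1-yl)-2H-chromen-6-yl](phenyl)methanone | CC(C)=CCc1c(OCOC)c(C(=O)c2ccccc2)c(OCOC)c2C=CC(C)(C)Oc12
F6 | step 8 | phenyl(2,4,6-trihydroxyphenyl)methanone | O=C(c1ccccc1)c1c(O)cc(O)cc1O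
F7 | step 8 | 2-benzoyl-3,5-dihydroxy-4,6,6-tris(3-methylbut-2-en-1-yl)cyclohexa-2,4-dien-1-one | CC(C)=CCC1=C(O)C(CC=C(C)C)(CC=C(C)C)C(=O)C(C(=O)c2ccccc2)=C1O
F8 | step 8 | 2-benzoyl-3-hydroxy-4,4-bis(3-methylbut-2-en-1-yl)-6-(3-methylbut-2-en-1-ylidene)cyclohex-2-ene-1,5-dione, side chain syn to the C5 carbonyl | CC(C)=C/C=C1\C(=O)C(CC=C(C)C)(CC=C(C)C)C(O)=C(C(=O)c2ccccc2)C1=O
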